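## The problem

Target **15** is a sesquiterpenoid ether of umbelliferone: a 2,2,4-trimethylcyclohexanone carrying a five-carbon chain that ends in the aryl ether. The ring is numbered C1 (gem-dimethyl carbon), C2 (ketone), C3, C4, C5 (ring carbinol) and C6 (CH bearing the chain). The chain runs C7 to C11, with C9 the chain carbinol and C11 the OCH2 group.

Three stereocentres must be set. C5 (S) and C6 (S) are adjacent and place the C5 hydroxyl trans to the chain. C9 (R) is a tertiary methyl carbinol two methylenes away from the ring. C6 can steer events at C5, but no ring centre can reach C9, whose two larger substituents are both CH2CH2 arms, so C9 needs reagent control that tells methyl from methylene.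

The quaternary C1 flanks both the ketone and C6, which makes late carbon–carbon bond formation on the ring unattractive. The two tertiary alcohols are prone to ionisation and dehydration under acid. The coumarin lactone and its C3–C4 olefin would not survive organolithium bases, hydride, ozone or catalytic hydrogenation.

The enabling feature is that the C2 carbonyl and the C5 carbinol sit 1,4 across the ring and C5 carries no hydrogen. This is the pattern left by base-induced opening of a peroxide bridging C2 and C5, and with hydrogen only on C2 that opening can run in one direction only.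

## Retrosynthesis

**C11–O aryl ether.** Cutting this bond divides **15** into triol **13** and umbelliferone **14**. The cut is placed last because every earlier operation (amide base, ozone, hydride, hydrogen) would damage the coumarin. The forward Mitsunobu reaction must select one primary hydroxyl among three; the other two are tertiary and cannot be activated.

**C3–C4 saturation and the C11 terminus.** Triol **13** is traced to enone triol **12**, and the hydroxyethyl end of **12** to the allyl group of hydroxy enone **10** through aldehyde **11**. An allyl group is the simplest two-carbon carbinol precursor that tolerates all earlier chemistry. The cleavage must precede the hydrogenation, which would otherwise reduce the allyl olefin. Ozone has to prefer the monosubstituted olefin over the enone olefin, and the hydride the aldehyde over the C2 ketone.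

**C2–O and C5–O (key disconnection).** Both ring oxygens of **10** are removed together: **10** is the opened form of endoperoxide **9**, which is the singlet-oxygen adduct of ring diene **8**. Stepwise oxidation of C2 and C5 would need two selective operations and separate control of C5. Here one operation installs the whole oxidation pattern and the C5 centre from C6. Diene **8** has two oxygens and one stereocentre fewer and still holds the full carbon skeleton. The forward reaction needs oxygen to add anti to the C6 chain and to leave the allyl olefin alone.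

**The C2=C3 olefin.** Diene **8** is traced through tosylhydrazone **7** and enone **6** to ring monoene **5**. Allylic bromination and dehydrobromination would be shorter but is not defensible. The ring olefin has three allylic sites (C3, C6 and the C5 methyl), the allyl radical is ambident, and an ionising allylic halide tends towards the more substituted 3,5-diene. Oxidation at C3 followed by hydrazone-directed α′ deprotonation fixes the new olefin at C2=C3 by mechanism. The cost is one or two extra steps.

**C9–C10.** Carbinol **5** comes from methyl ketone **3** and allylboronic acid pinacol ester **4**. This bond is chosen because it creates C9 under catalyst control and delivers the masked hydroxyethyl group in the same step. The reaction must discriminate methyl from the CH2CH2 arm at the carbonyl.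

**C7–C8 saturation and the source of C6.** Ketone **3** is the conjugate-reduction product of (S)-α-ionone **2**, obtained by resolution of commercial racemic α-ionone **1**. α-Ionone supplies thirteen of the fifteen skeletal carbons, the gem-dimethyl group, the C5 methyl, the C6 centre and an olefin exactly where the diene is to be developed.

## Roads not taken

**Alternative 1:** Baeyer–Villiger fragmentation of a trans-hydrindanone.
- Cut: the C5–O bond is traced to a C5–C9 bond, folding ring and chain into trans-hydrindanone ketal **A2**, which descends from the (S)-Hajos–Parrish ketone **A1**.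
- Forward key step: a peracid inserts oxygen between C9 and the quaternary C5 with retention, giving δ-lactone **A3**.
- Merits: C5 comes from an enantiopure, catalytically made bicycle and C6 from the ring fusion. The C5/C6 relationship is therefore fixed by a covalent ring, not by a facial preference. Migration of the quaternary carbon is the normal aptitude. In this respect the alternative is safer than the chosen plan.
- Weak points: reaching **A2** from **A1** needs deconjugative gem-dimethylation, a trans-selective reduction of the ring fusion (hydrindanes favour cis) and differentiation of two ketones with the more hindered one ketalised. After **A3** the lactone carbonyl must still be turned into the C9 methyl carbinol, so the methyl-versus-methylene problem returns late, beside a free C5 hydroxyl that can close onto C9.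
- Comparison: the chosen plan sets against this its short sequence and a skeleton that is complete from the start, and accepts a facial-selectivity risk at C5 in exchange.

**Alternative 2:** asymmetric Diels–Alder reaction of an oxidised linalool enal.
- Cut: C1–C6 and C4–C5, dividing the ring into enal **A5** (chain, C9 and coumarin already in place, derived from (R)-linalool **A4**) and siloxydiene **A6**.
- Forward key step: a chiral oxazaborolidinium Lewis acid activates **A5** and **A6** adds across its olefin to give cyclohexene silyl enol ether **A7**.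
- Merits: it is the most convergent plan. C9 comes from the chiral pool, which is better than the asymmetric ketone allylation used here. The C5/C6 relationship follows from the (E)-olefin geometry, and endo/exo selectivity is irrelevant because the diene termini carry no stereochemical label.
- Weak points: the bond that must lead in an asynchronous transition state joins the β-carbon of an α,β-disubstituted enal to a fully substituted diene terminus, creating the quaternary C1 next to C6. Dienes with a disubstituted terminus reach the s-cis form poorly. The coumarin lactone competes for the Lewis acid. **A7** carries a formyl group at C5, so the carbinol needs a later oxidative excision of that carbon in the presence of the coumarin and an enol ether.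
- Comparison: it is better on convergence and on C9. The chosen plan offers a key step from a well-populated reaction class, against a cycloaddition without close precedent.

**Alternative 3:** proline-catalysed enolexo aldol closure of an achiral keto aldehyde.
- Cut: C5–C6, opening the ring to 3,3-dimethyl-4,7-dioxooctanal **A8**.
- Forward key step: enamine formation at the aldehyde and attack of C6 on the C5 methyl ketone give hydroxy aldehyde **A9**.
- Merits: both ring stereocentres and the C2 ketone arise in one catalytic step from an achiral chain, with no resolution. The chosen plan discards half of the α-ionone, so this is a real advantage.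
- Weak points: **A8** offers several competing closures (enamine of the methyl ketone onto the aldehyde, cyclopentenone formation from the 1,4-diketone). Ketone acceptors are poor in enamine aldol chemistry. **A9** is a β-hydroxy aldehyde with an α-hydrogen and can revert, epimerise or dehydrate. The C7–C11 chain with C9 must then be attached to a neopentyl-type aldehyde.
- Comparison: the ring is reached faster, but the chain and C9 remain to be built. The chosen plan starts with thirteen carbons and C6 in place and spends its steps on functional-group changes of known type.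

Key step: step 7

Assumptions:
- The enantiomers of α-ionone are taken to be separable on a polysaccharide chiral phase, with the (S)-fraction identified by chiroptical comparison.
- In step 3, (R,R)-i-Pr-DuPHOS is taken to deliver allyl to the Si face. If the first run shows the opposite sense, the (S,S)-ligand is used and nothing else changes.
- The descriptor of ring carbon C6 changes from S (compounds **2**–**7**) to R (compound **8**) for priority reasons only; its geometry is the same throughout.

## Route

Step 1
Reactants: 1 racemic α-ionone, (3E)-4-(2,6,6-trimethylcyclohex-2-en-1-yl)but-3-en-2-one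
Product: 2 (S)-α-ionone, (3E)-4-[(1S)-2,6,6-trimethylcyclohex-2-en-1-yl]but-3-en-2-one
Conditions: preparative chiral SFC, amylose tris(3,5-dimethylphenylcarbamate) phase, CO2/i-PrOH, 35 °C; (S)-fraction collected
Reagents that add atoms: none
Why: Chromatographic resolution on a polysaccharide chiral stationary phase: the enantiomers form diastereomeric adsorbates of different stability, no bond is made or broken, and the enone chromophore allows UV-triggered collection of the (S)-fraction.

Step 2
Reactants: 2 (S)-α-ionone
Product: 3 4-[(1S)-2,6,6-trimethylcyclohex-2-en-1-yl]butan-2-one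
Conditions: [(Ph3P)CuH]6 (0.25 equiv), H2O (2 equiv), degassed PhH, rt
Reagents that add atoms: none
Why: Conjugate reduction with the hexameric triphenylphosphine copper hydride: hydride goes to C7 and the copper enolate is protonated by water; the isolated trisubstituted ring olefin is untouched and the neutral medium does not remove the C6 hydrogen (γ to the carbonyl in 2), so the (S) centre persists.

Step 3
Reactants: 3 4-[(1S)-2,6,6-trimethylcyclohex-2-en-1-yl]butan-2-one; 4 allylboronic acid pinacol ester
Product: 5 (3R)-3-methyl-1-[(1S)-2,6,6-trimethylcyclohex-2-en-1-yl]hex-5-en-3-ol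
Conditions: CuF2·2H2O (3 mol %), (R,R)-i-Pr-DuPHOS (6 mol %), La(Oi-Pr)3 (4.5 mol %), DMF, −40 °C; aq. NH4Cl
Reagents that add atoms: none
Why: Catalytic asymmetric allylboration of a ketone: transmetalation from boron gives a bisphosphine-bound allylcopper nucleophile (monovalent copper), with La(Oi-Pr)3 speeding turnover; allyl must reach the Si face of the C9 carbonyl (O > CH2CH2R > CH3) to give (R), and because C6 is four bonds away the outcome is under catalyst control alone.

Step 4
Reactants: 5 (3R)-3-methyl-1-[(1S)-2,6,6-trimethylcyclohex-2-en-1-yl]hex-5-en-3-ol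
Product: 6 (4S)-4-[(3R)-3-hydroxy-3-methylhex-5-en-1-yl]-3,5,5-trimethylcyclohex-2-en-1-one
Conditions: Rh2(cap)4 (cap = caprolactamate, 1 mol %), t-BuOOH (70% aq., 5 equiv), ClCH2CH2Cl, 40 °C
Reagents that add atoms: tert-butyl hydroperoxide, CC(C)(C)OO
Why: Radical allylic oxidation: the tert-butylperoxyl radical abstracts a C3 hydrogen, the allyl radical is trapped at C3 as a mixed peroxide and this collapses to the conjugated enone; C3 is the only unhindered secondary allylic site of the electron-rich ring olefin (C6–H lies between two fully substituted carbons, the allyl CH2 belongs to a less reactive monosubstituted olefin), the tertiary alcohol cannot be oxidised, and no base is present to epimerise C6.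

Step 5
Reactants: 6 (4S)-4-[(3R)-3-hydroxy-3-methylhex-5-en-1-yl]-3,5,5-trimethylcyclohex-2-en-1-one
Product: 7 N'-[(4S)-4-[(3R)-3-hydroxy-3-methylhex-5-en-1-yl]-3,5,5-trimethylcyclohex-2-en-1-ylidene]-4-methylbenzenesulfonohydrazide
Conditions: TsNHNH2 (1.1 equiv), PPTS (cat.), EtOH, 50 °C
Reagents that add atoms: p-toluenesulfonyl hydrazide, Cc1ccc(cc1)S(=O)(=O)NN
Why: Acid-catalysed condensation of a sulfonyl hydrazide with the only carbonyl group; β,β-disubstitution of the enone disfavours conjugate addition, and the buffered medium leaves the tertiary alcohol and the γ-acidic C6–H alone.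

Step 6
Reactants: 7 N'-[(4S)-4-[(3R)-3-hydroxy-3-methylhex-5-en-1-yl]-3,5,5-trimethylcyclohex-2-en-1-ylidene]-4-methylbenzenesulfonohydrazide
Product: 8 (3R)-3-methyl-1-[(1R)-2,6,6-trimethylcyclohexa-2,4-dien-1-yl]hex-5-en-3-ol
Conditions: LiN(i-Pr)2 (3.5 equiv), THF, −78 °C → rt; H2O
Reagents that add atoms: none
Why: Shapiro-type elimination of an α,β-unsaturated tosylhydrazone to a 1,3-diene: after the O–H and N–H protons are removed the amide takes the α′ hydrogen at C2 (syn to the hydrazone nitrogen anion), sulfinate and N2 are expelled and the C3 vinyl anion is protonated, so the new olefin sits at C2=C3; the parent case is isophorone tosylhydrazone giving 1,5,5-trimethylcyclohexa-1,3-diene, and C6 is not involved.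

Step 7
Reactants: 8 (3R)-3-methyl-1-[(1R)-2,6,6-trimethylcyclohexa-2,4-dien-1-yl]hex-5-en-3-ol
Product: 10 (4S,5S)-4-hydroxy-5-[(3R)-3-hydroxy-3-methylhex-5-en-1-yl]-4,6,6-trimethylcyclohex-2-en-1-one, via endoperoxide 9 (not isolated)
Conditions: O2, 5,10,15,20-tetraphenylporphyrin (0.5 mol %), white LEDs, CH2Cl2, −20 °C; then Et3N (1.5 equiv), 0 °C → rt
Reagents that add atoms: dioxygen, O=O
Why: Energy transfer from the excited porphyrin gives singlet oxygen, which adds suprafacially across C2 and C5 of the s-cis ring diene in a [4+2] cycloaddition; the closest known class is photooxygenation of cyclohexa-1,3-dienes followed by Kornblum–DeLaMare rearrangement to 4-hydroxycyclohex-2-enones. The only ring closed is the transient 1,2-dioxine of 9, formed in this concerted [π4s+π2s] mode as an O–O bridge over the carbocycle and reopened in the same flask, so no ring remains. Et3N then removes the C2 bridgehead hydrogen with O–O heterolysis, giving the C2 ketone and, after protonation, the C5 tertiary alcohol. The new C5 centre is set by the diene face that oxygen takes, and C6 controls this: only the face anti to the chain can be presented free of a pseudoaxial group (in the conformer with the chain pseudoequatorial the axial C1 methyl points to the far side), whereas the syn face always carries either the chain or that methyl. The C2 centre of 9 is transient and disappears on opening. The direction of opening is structural, since C5 bears a methyl group and no hydrogen. Chemoselectivity rests on the large rate gap between a cisoid 1,3-diene and a monosubstituted olefin towards singlet oxygen, and low temperature with prompt base treatment keeps 9 from rearranging to a bis-epoxide.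

Step 8
Reactants: 10 (4S,5S)-4-hydroxy-5-[(3R)-3-hydroxy-3-methylhex-5-en-1-yl]-4,6,6-trimethylcyclohex-2-en-1-one
Product: 12 (4S,5S)-5-[(3R)-3,5-dihydroxy-3-methylpentyl]-4-hydroxy-4,6,6-trimethylcyclohex-2-en-1-one, via aldehyde 11 (not isolated)
Conditions: O3, pyridine (3 equiv), CH2Cl2, −78 °C (Sudan Red 7B end point); N2 purge; then NaBH(OAc)3 (3 equiv), AcOH, 0 °C → rt
Reagents that add atoms: ozone, [O-][O+]=O
Why: Ozonolysis followed by hydride reduction: electrophilic ozone cleaves the monosubstituted olefin far faster than the electron-poor enone olefin (dye end point), pyridine diverts the carbonyl oxide so that aldehyde 11 forms directly, and NaBH(OAc)3 reduces the β-hydroxy aldehyde (assisted by the C9 hydroxyl) but not the hindered conjugated C2 ketone; no stereocentre is involved.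

Step 9
Reactants: 12 (4S,5S)-5-[(3R)-3,5-dihydroxy-3-methylpentyl]-4-hydroxy-4,6,6-trimethylcyclohex-2-en-1-one
Product: 13 (3S,4S)-3-[(3R)-3,5-dihydroxy-3-methylpentyl]-4-hydroxy-2,2,4-trimethylcyclohexan-1-one
Conditions: H2 (1 atm), 10% Pd/C, EtOAc, rt
Reagents that add atoms: none
Why: Heterogeneous catalytic hydrogenation of the cis-disubstituted enone olefin; C3 and C4 become methylenes so no stereocentre is created, the ketone and hydroxyls are inert, and a neutral aprotic solvent keeps hydrogenolysis of the allylic C5–O bond in check.

Step 10
Reactants: 13 (3S,4S)-3-[(3R)-3,5-dihydroxy-3-methylpentyl]-4-hydroxy-2,2,4-trimethylcyclohexan-1-one; 14 umbelliferone (7-hydroxy-2H-chromen-2-one)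
Product: 15 7-{[(3R)-3-hydroxy-5-[(1S,6S)-6-hydroxy-2,2,6-trimethyl-3-oxocyclohexyl]-3-methylpentyl]oxy}-2H-chromen-2-one
Conditions: PPh3 (1.3 equiv), DIAD (1.3 equiv), THF, 0 °C → rt
Reagents that add atoms: none
Why: Mitsunobu etherification: the acidic phenol is alkylated by the oxyphosphonium ion of the primary alcohol, the two tertiary alcohols cannot be activated for substitution, no stereocentre is touched, and placing the coumarin last spares it from base, hydride, ozone and hydrogen.

## Compound list

1 | racemic α-ionone, (3E)-4-(2,6,6-trimethylcyclohex-2-en-1-yl)but-3-en-2-one | CC(=O)/C=C/C1C(C)=CCCC1(C)C | starting material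
2 | (S)-α-ionone, (3E)-4-[(1S)-2,6,6-trimethylcyclohex-2-en-1-yl]but-3-en-2-one | CC(=O)/C=C/[C@@H]1C(C)=CCCC1(C)C | intermediate
3 | 4-[(1S)-2,6,6-trimethylcyclohex-2-en-1-yl]butan-2-one | CC(=O)CC[C@@H]1C(C)=CCCC1(C)C | intermediate
4 | allylboronic acid pinacol ester, 2-allyl-4,4,5,5-tetramethyl-1,3,2-dioxaborolane | C=CCB1OC(C)(C)C(C)(C)O1 | starting material
5 | (3R)-3-methyl-1-[(1S)-2,6,6-trimethylcyclohex-2-en-1-yl]hex-5-en-3-ol | C=CC[C@](C)(O)CC[C@@H]1C(C)=CCCC1(C)C | intermediate
6 | (4S)-4-[(3R)-3-hydroxy-3-methylhex-5-en-1-yl]-3,5,5-trimethylcyclohex-2-en-1-one | C=CC[C@](C)(O)CC[C@@H]1C(C)=CC(=O)CC1(C)C | intermediate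
7 | N'-[(4S)-4-[(3R)-3-hydroxy-3-methylhex-5-en-1-yl]-3,5,5-trimethylcyclohex-2-en-1-ylidene]-4-methylbenzenesulfonohydrazide (C=N geometry not fixed) | C=CC[C@](C)(O)CC[C@@H]1C(C)=CC(=NNS(=O)(=O)c2ccc(C)cc2)CC1(C)C | intermediate
8 | (3R)-3-methyl-1-[(1R)-2,6,6-trimethylcyclohexa-2,4-dien-1-yl]hex-5-en-3-ol | C=CC[C@](C)(O)CC[C@@H]1C(C)=CC=CC1(C)C | intermediate
9 | (3R)-3-methyl-1-[(1S,4R,7S)-1,8,8-trimethyl-2,3-dioxabicyclo[2.2.2]oct-5-en-7-yl]hex-5-en-3-ol | C=CC[C@](C)(O)CC[C@@H]1[C@]2(C)C=C[C@@H](OO2)C1(C)C | intermediate
10 | (4S,5S)-4-hydroxy-5-[(3R)-3-hydroxy-3-methylhex-5-en-1-yl]-4,6,6-trimethylcyclohex-2-en-1-one | C=CC[C@](C)(O)CC[C@@H]1[C@@](C)(O)C=CC(=O)C1(C)C | intermediate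
11 | (3R)-3-hydroxy-5-[(1S,2S)-2-hydroxy-2,6,6-trimethyl-5-oxocyclohex-3-en-1-yl]-3-methylpentanal | O=CC[C@](C)(O)CC[C@@H]1[C@@](C)(O)C=CC(=O)C1(C)C | intermediate
12 | (4S,5S)-5-[(3R)-3,5-dihydroxy-3-methylpentyl]-4-hydroxy-4,6,6-trimethylcyclohex-2-en-1-one | OCC[C@](C)(O)CC[C@@H]1[C@@](C)(O)C=CC(=O)C1(C)C | intermediate
13 | (3S,4S)-3-[(3R)-3,5-dihydroxy-3-methylpentyl]-4-hydroxy-2,2,4-trimethylcyclohexan-1-one | OCC[C@](C)(O)CC[C@@H]1[C@@](C)(O)CCC(=O)C1(C)C | intermediate
14 | umbelliferone, 7-hydroxy-2H-chromen-2-one | Oc1ccc2ccc(=O)oc2c1 | starting material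
15 | 7-{[(3R)-3-hydroxy-5-[(1S,6S)-6-hydroxy-2,2,6-trimethyl-3-oxocyclohexyl]-3-methylpentyl]oxy}-2H-chromen-2-one | CC1(C)C(=O)CC[C@](C)(O)[C@H]1CC[C@@](C)(O)CCOc1ccc2ccc(=O)oc2c1 | target

## Step count and least certain steps

Total steps: 10. Longest linear sequence: 10 steps (**1** to **15**).

**Step 7 (key step).** The most likely failure is insufficient facial discrimination, because the axial C1 methyl competes with the C6 chain as a shielding group and part of the oxygen may enter syn to the chain. A competing ene-type hydroperoxidation at the C4=C5 olefin (hydrogens on the C5 methyl and C6) is the second risk.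

The fallback leaves the route at enone **6** and rejoins it at **10** without singlet oxygen:
- Alkaline hydrogen peroxide (LiOH, H2O2, MeOH, 0 °C) adds to C5 anti to the chain and closes to the epoxy ketone F1.
- Wharton transposition (N2H4·H2O, cat. AcOH, MeOH) gives the tertiary allylic alcohol F2 with the olefin at C3=C4.
- SeO2/t-BuOOH hydroxylates the only allylic C–H position, C2, by the ene/[2,3] sequence, giving the ene diol F3.
- MnO2 oxidises the secondary allylic alcohol to **10**.

**Step 3.** Enantioface discrimination between methyl and the CH2CH2 arm may be incomplete. The resulting C9 epimer has its centres too far apart for easy separation.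

The fallback leaves at **3** and rejoins at **5**, setting C9 by epoxidation:
- Horner–Wadsworth–Emmons olefination (triethyl phosphonoacetate, NaH, THF) and removal of the minor (Z)-isomer give the (E)-enoate F4.
- i-Bu2AlH gives the allylic alcohol F5.
- Sharpless asymmetric epoxidation (Ti(Oi-Pr)4, D-(−)-diethyl tartrate, t-BuOOH, 4 Å sieves, −20 °C) selects the allylic olefin over the ring olefin and gives the (2R,3R)-epoxy alcohol F6.
- NaAlH2(OCH2CH2OMe)2 delivers hydride to C10 and gives the (R)-1,3-diol F7.
- TEMPO/PhI(OAc)2 oxidises the primary alcohol to the hydroxy aldehyde F8.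
- Ph3P=CH2 (from Ph3PCH3Br and KN(SiMe3)2, THF, −78 → 0 °C) gives **5**.

**Step 4.** Hydrogen abstraction may lack site selectivity (C6–H, C5 methyl, the allyl CH2), the allyl radical may be trapped at the tertiary C5 terminus, or over-oxidation may occur.

The fallback leaves at **5** and rejoins at **6** by two-electron chemistry:
- mCPBA (1.0 equiv, NaHCO3, CH2Cl2, 0 °C) epoxidises the trisubstituted ring olefin in preference to the terminal one, giving the ring epoxide F9. Either face serves, because C5 becomes sp2 again.
- NaSePh (from PhSeSePh and NaBH4, EtOH) opens the epoxide at the secondary C4 to the hydroxy selenide F10.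
- H2O2 triggers selenoxide syn-elimination, which can only run towards C3, giving the tertiary allylic alcohol F11.
- Pyridinium chlorochromate, (C5H5NH)[CrO3Cl], effects the oxidative 1,3-transposition to **6**.

**Step 6.** Deprotonation may occur at the wrong site (the γ-hydrogen at C6 or the C5 methyl instead of C2), giving isomeric dienes or loss of configuration at C6. Sluggish hydrazone formation in step 5 would have the same consequence.

The fallback leaves at **6** and rejoins at **8**, bypassing **7**:
- Kinetic α′-enolisation (LiN(i-Pr)2, 2.2 equiv, THF, −78 °C) and O-sulfonylation with PhNTf2 give the dienyl triflate F12.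
- Pd(OAc)2/PPh3 with Bu3N and HCO2H (DMF, 60 °C) replaces the triflate by hydrogen through oxidative addition to zerovalent palladium and formate hydride transfer, giving **8**.

**Step 8.** Ozone may attack the enone olefin, the hydride may reduce the C2 ketone, or the β-hydroxy aldehyde may undergo retro-aldol cleavage before it is reduced.

The fallback leaves at **10** and rejoins at **13**, skipping **12**:
- Conjugate reduction with [(Ph3P)CuH]6 (wet PhH) removes the enone olefin first, giving the saturated hydroxy ketone F13.
- Ozonolysis, now without a competing olefin, gives the keto aldehyde F14.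
- NaBH(OAc)3 reduces F14 to **13**.

## Further compounds

F1 | step 7 | (1R,5S,6R)-5-[(3R)-3-hydroxy-3-methylhex-5-en-1-yl]-4,4,6-trimethyl-7-oxabicyclo[4.1.0]heptan-2-one | C=CC[C@](C)(O)CC[C@@H]1[C@@]2(C)O[C@H]2C(=O)CC1(C)C
F2 | step 7 | (1S,6S)-6-[(3R)-3-hydroxy-3-methylhex-5-en-1-yl]-1,5,5-trimethylcyclohex-2-en-1-ol | C=CC[C@](C)(O)CC[C@@H]1[C@@](C)(O)C=CCC1(C)C
F3 | step 7 | (1S,6S)-6-[(3R)-3-hydroxy-3-methylhex-5-en-1-yl]-1,5,5-trimethylcyclohex-2-ene-1,4-diol (C4 epimers) | C=CC[C@](C)(O)CC[C@@H]1[C@@](C)(O)C=CC(O)C1(C)C
F4 | step 3 | ethyl (2E)-3-methyl-5-[(1S)-2,6,6-trimethylcyclohex-2-en-1-yl]pent-2-enoate | CCOC(=O)/C=C(\C)CC[C@@H]1C(C)=CCCC1(C)C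
F5 | step 3 | (2E)-3-methyl-5-[(1S)-2,6,6-trimethylcyclohex-2-en-1-yl]pent-2-en-1-ol | OC/C=C(\C)CC[C@@H]1C(C)=CCCC1(C)C
F6 | step 3 | [(2R,3R)-3-methyl-3-{2-[(1S)-2,6,6-trimethylcyclohex-2-en-1-yl]ethyl}oxiran-2-yl]methanol | OC[C@H]1O[C@]1(C)CC[C@@H]2C(C)=CCCC2(C)C
F7 | step 3 | (3R)-3-methyl-5-[(1S)-2,6,6-trimethylcyclohex-2-en-1-yl]pentane-1,3-diol | OCC[C@](C)(O)CC[C@@H]1C(C)=CCCC1(C)C
F8 | step 3 | (3R)-3-hydroxy-3-methyl-5-[(1S)-2,6,6-trimethylcyclohex-2-en-1-yl]pentanal | O=CC[C@](C)(O)CC[C@@H]1C(C)=CCCC1(C)C
F9 | step 4 | (3R)-3-methyl-1-[(2S)-1,3,3-trimethyl-7-oxabicyclo[4.1.0]heptan-2-yl]hex-5-en-3-ol (epoxide diastereomers) | C=CC[C@](C)(O)CC[C@@H]1C2(C)OC2CCC1(C)C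
F10 | step 4 | (6S)-6-[(3R)-3-hydroxy-3-methylhex-5-en-1-yl]-1,5,5-trimethyl-2-(phenylselanyl)cyclohexan-1-ol (C1/C2 diastereomers) | C=CC[C@](C)(O)CC[C@@H]1C(C)(O)C([Se]c2ccccc2)CCC1(C)C
F11 | step 4 | (6S)-6-[(3R)-3-hydroxy-3-methylhex-5-en-1-yl]-1,5,5-trimethylcyclohex-2-en-1-ol (C1 epimers) | C=CC[C@](C)(O)CC[C@@H]1C(C)(O)C=CCC1(C)C
F12 | step 6 | (5R)-5-[(3R)-3-hydroxy-3-methylhex-5-en-1-yl]-4,6,6-trimethylcyclohexa-1,3-dien-2-yl trifluoromethanesulfonate | C=CC[C@](C)(O)CC[C@@H]1C(C)=CC(OS(=O)(=O)C(F)(F)F)=CC1(C)C
F13 | step 8 | (3S,4S)-4-hydroxy-3-[(3R)-3-hydroxy-3-methylhex-5-en-1-yl]-2,2,4-trimethylcyclohexan-1-one | C=CC[C@](C)(O)CC[C@@H]1[C@@](C)(O)CCC(=O)C1(C)C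
F14 | step 8 | (3R)-3-hydroxy-5-[(1S,6S)-6-hydroxy-2,2,6-trimethyl-3-oxocyclohexyl]-3-methylpentanal | O=CC[C@](C)(O)CC[C@@H]1[C@@](C)(O)CCC(=O)C1(C)C
A1 | alternative 1 | (S)-Hajos–Parrish ketone, (7aS)-7a-methyl-2,3,7,7a-tetrahydro-1H-indene-1,5(6H)-dione | C[C@]12CCC(=O)C=C1CCC2=O
A2 | alternative 1 | (3aS,7aS)-4,4,7a-trimethyloctahydro-1H-indene-1,5-dione 5-(ethylene ketal), trans-fused | CC1(C)C2(OCCO2)CC[C@]3(C)C(=O)CC[C@@H]13
A3 | alternative 1 | (4aS,8aS)-6,6-(ethylenedioxy)-5,5,8a-trimethyloctahydro-2H-chromen-2-one, trans-fused δ-lactone | CC1(C)C2(OCCO2)CC[C@]3(C)OC(=O)CC[C@@H]13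
A4 | alternative 2 | (R)-linalool, (3R)-3,7-dimethylocta-1,6-dien-3-ol | C=C[C@](C)(O)CCC=C(C)C
A5 | alternative 2 | (2E,6R)-2,6-dimethyl-8-[(2-oxo-2H-chromen-7-yl)oxy]-6-[(triethylsilyl)oxy]oct-2-enal | O=C/C(C)=C/CC[C@@](C)(O[Si](CC)(CC)CC)CCOc1ccc2ccc(=O)oc2c1
A6 | alternative 2 | 4-methyl-3-[(triisopropylsilyl)oxy]penta-1,3-diene | C=CC(O[Si](C(C)C)(C(C)C)C(C)C)=C(C)C
A7 | alternative 2 | 7-{[(3R)-5-[(1S,6S)-6-formyl-2,2,6-trimethyl-3-[(triisopropylsilyl)oxy]cyclohex-3-en-1-yl]-3-methyl-3-[(triethylsilyl)oxy]pentyl]oxy}-2H-chromen-2-one | CC1(C)C(O[Si](C(C)C)(C(C)C)C(C)C)=CC[C@](C)(C=O)[C@H]1CC[C@@](C)(O[Si](CC)(CC)CC)CCOc1ccc2ccc(=O)oc2c1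
A8 | alternative 3 | 3,3-dimethyl-4,7-dioxooctanal | O=CCC(C)(C)C(=O)CCC(C)=O
A9 | alternative 3 | (1S,2S)-2-hydroxy-2,6,6-trimethyl-5-oxocyclohexane-1-carbaldehyde | CC1(C)C(=O)CC[C@](C)(O)[C@H]1C=O
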